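The numbers in the tables stem from a simulated flask for substances that don't exist.

The meeting opened on a leftover: Saturday's flask read 0.2% of substrate at 3.00 min, against a scatter of 0.3 percentage points, although the last portion fell due at that minute. The chair concluded that the reading came just before that portion, so that 75.0% of the charge had gone in.

| flask | substrate | partner | remark | time |
|---|---|---|---|---|
| Saturday's | 0.14 M (in portions, 4) | 0.55 M | run made earlier; portions every 1.0 min |  |
| Tuesday's | 0.23 M (in portions, 4) | 0.55 M | run made earlier; portions every 1.0 min |  |
| Friday's | 0.40 M (in portions, 4) | 0.55 M | run made earlier; portions every 1.0 min |  |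
| gamma | 0.12 M (in portions, 4) | 0.550 M | the portions of substrate follow each other after 1.0 min, the first at the start | 6.0 min |
| zeta | 0.25 M (in portions, 4) | 0.550 M | the portions of substrate follow each other after 1.0 min, the first at the start | 6.0 min |
| delta | 0.50 M (in portions, 4) | 0.550 M | the portions of substrate follow each other after 1.0 min, the first at the start | 6.0 min |

| run | time / min | target / % | substrate / % |
|---|---|---|---|
| Saturday's | 0.250 | 3.3 | 2.2 |
| Saturday's | 0.417 | 5.1 | 0.8 |
| Saturday's | 0.833 | 8.6 | 0.3 |
| Saturday's | 1.50 | 16.4 | 0.3 |
| Saturday's | 3.00 | 31.5 | 0.2 |
| Tuesday's | 0.250 | 3.6 | 2.3 |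
| Tuesday's | 0.833 | 8.8 | 0 |
| Tuesday's | 1.33 | 14.6 | 0.9 |
| Tuesday's | 2.00 | 20.4 | 0.1 |
| Tuesday's | 3.00 | 31.2 | 0.2 |
| Friday's | 0.250 | 3.0 | 2.0 |
| Friday's | 0.833 | 8.5 | 0.1 |
| Friday's | 1.33 | 14.4 | 1.7 |
| Friday's | 2.00 | 19.5 | 0 |
| Friday's | 3.00 | 28.9 | 0 |

(each reading ± 0.3 percentage points)

- what may be going on: substrate -> open intermediate; target <-> isomer of the product; partner -> second intermediate; open intermediate + second intermediate -> target
- "hardly changes" means that all values lie within two and a half points (for a concentration: within two and a half percent of the largest)

- [target] at the end for gamma, zeta, delta, in this order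
- the shape of the row from first to last (rises all the way / rises, then falls / falls all the way / falls, then rises / hardly changes)

The bench chemist proposed following one molecule. Substrate opens, the open intermediate waits for the second intermediate that partner becomes, and the target formed may turn into isomer of the product. Saturday's target reading, divided by the share charged, gave 42.0%, and she named this φ, the chance that a molecule charged so far stands as target at that reading. Tuesday's run gave 41.6% and Friday's 38.5%.

She noted that partner exceeds the substrate charge in gamma, zeta and delta, which makes substrate the limiting reagent. She therefore multiplied each charge by φ from the nearest earlier run, and her own reckoning gave 0.0504 M, 0.104 M and 0.193 M. The chair objected that the newest portion would be older at the end, 3.00 min against 1.0 min, so she called these figures slightly low.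

The forecaster held to 0.045 M, 0.089 M and 0.154 M, a row that rises all the way, and said: “The percentage falls, but the concentration still rises throughout.” The bench reckoning stood higher at each point, with the same shape.

    substrate → open intermediate (k = 0.158 s⁻¹)
    target ⇌ isomer of the product (K = 1.19, k = 0.0161 s⁻¹)
    partner → second intermediate (k = 0.431 s⁻¹)
    open intermediate + second intermediate → target (k = 0.0284 L mol⁻¹ s⁻¹)

The flasks ended at 0.0544 M, 0.110 M and 0.195 M, a row that rises all the way; φ from Saturday's run had given 0.0504 M for gamma, and φ from Friday's run 0.193 M for delta. In gamma, target and isomer of the product relax into each other, both ways together and by that step alone, with a half-life of 0.390 min, shorter than the run of 6.0 min. At 6.00 min gamma held 45.3% of its charge as target, 50.1% as isomer of the product and 4.59% as open intermediate, while delta at 6.00 min held 39.1% as target, 42.4% as isomer of the product and 18.5% as open intermediate.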